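**Retrosynthetic overview**
- The hydroxyquinone is opened last: Teuber oxidation of the 2',4'-dihydroxy-3'-prenylphenyl chroman 24 at C5', the only free position para to the 2'-hydroxyl.
- The chroman O1–C2 bond comes from Mitsunobu closure of phenol–alcohol 21, itself the LiAlH4 reduction product of 3-aryl dihydrocoumarin 20.
- Lactone 20 is cut at C3–C4 and O1–C2 into ortho-quinone methide 19 (ring A, from sulfone 9) and the isothiourea-bound enolate of arylacetic acid 17. This formal [4+2] forms the pyran ring, the only ring built, and sets C3.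
- The strategy rests on the pyran ring O1–C2–C3–C4 fused to ring A at C4a/C8a: its single stereocentre C3 lies between the unsubstituted benzylic C4 and the oxygen-bearing C2, the pattern of a CH2-terminated quinone methide joined to a two-carbon enolate.
- Sulfone 9 comes from 3,5-dimethoxyphenol (C4 lithiation/prenylation, ortho-formylation, reduction/sulfination); acid 17 comes from 4-bromoresorcinol (acetal protection, lithiation/prenylation, Br/Li exchange with ethylene oxide, oxidation).

Key step: step 10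

Remark: "prenyl" means 3-methylbut-2-en-1-yl; the (2S,3R) enantiomer of HyperBTM [(2S,3R)-3-isopropyl-2-phenyl-3,4-dihydro-2H-benzo[4,5]thiazolo[3,2-a]pyrimidine] is assumed, from the usual face-shielding model, to give the (3R) lactone, and the (2R,3S) catalyst would be used instead if the assay at diol 21 showed the opposite sense.

**Route**

Step 1
Reactants: 1 3,5-dimethoxyphenol
Product: 2 (3,5-dimethoxyphenoxy)triisopropylsilane
Conditions: TIPSCl, imidazole, DMF, rt
Reagents that add atoms: chlorotriisopropylsilane, CC(C)[Si](Cl)(C(C)C)C(C)C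
Why: Imidazole-assisted silylation of the phenol installs a bulky, non-coordinating group that should steer the following lithiation away from its own ortho positions.

Step 2
Reactants: 2 (3,5-dimethoxyphenoxy)triisopropylsilane; 3 prenyl bromide
Product: 5 (3,5-dimethoxy-4-prenylphenoxy)triisopropylsilane, via aryllithium 4 (not isolated)
Conditions: n-BuLi, TMEDA, THF, 0 °C → rt; then CuI (10 mol%), 3, −20 °C → rt
Reagents that add atoms: none
Why: Directed ortho-metalation should occur at C4, which lies between two coordinating methoxy groups while the flanks of the silyl ether are shielded, and the aryllithium is then allylated at the primary carbon of prenyl bromide under copper catalysis (SN2).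

Step 3
Reactants: 5 (3,5-dimethoxy-4-prenylphenoxy)triisopropylsilane
Product: 6 3,5-dimethoxy-4-prenylphenol
Conditions: Bu4NF, THF, 0 °C; then H2O
Reagents that add atoms: none
Why: Fluoride-induced desilylation is driven by the Si–F bond and leaves the aryl methyl ethers and the prenyl group untouched.

Step 4
Reactants: 6 3,5-dimethoxy-4-prenylphenol
Product: 7 6-hydroxy-2,4-dimethoxy-3-prenylbenzaldehyde
Conditions: MgCl2, Et3N, (CH2O)n, MeCN, 80 °C
Reagents that add atoms: paraformaldehyde (formaldehyde unit), C=O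
Why: In the Casnati–Skattebøl ortho-formylation the magnesium phenoxide delivers formaldehyde only ortho to the hydroxyl (both such positions are equivalent and the para position is blocked), and a second formaldehyde oxidises the benzylic alkoxide by hydride transfer.

Step 5
Reactants: 7 6-hydroxy-2,4-dimethoxy-3-prenylbenzaldehyde
Product: 9 3,5-dimethoxy-4-prenyl-2-[(4-methylphenyl)sulfonylmethyl]phenol, via salicyl alcohol 8 (not isolated)
Conditions: NaBH4, EtOH/THF, 0 °C; then TolSO2Na, AcOH/H2O, rt
Reagents that add atoms: sodium 4-methylbenzenesulfinate, Cc1ccc(cc1)S(=O)[O-].[Na+]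
Why: Borohydride reduction gives an ionisation-prone salicyl alcohol that under mild acid loses water to a donor-stabilised benzylic cation, which the soft sulfinate captures at sulfur (S-alkylation of a sulfinate) to give the sulfone as the thermodynamic product without isolating the labile alcohol.

Step 6
Reactants: 10 4-bromoresorcinol
Product: 11 1-bromo-2,4-bis(methoxymethoxy)benzene
Conditions: MOMCl, iPr2NEt, CH2Cl2, 0 °C → rt
Reagents that add atoms: chloromethyl methyl ether, COCCl
Why: Both phenols undergo Williamson-type O-alkylation by the reactive chloromethyl ether, giving acetals that later direct lithiation.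

Step 7
Reactants: 11 1-bromo-2,4-bis(methoxymethoxy)benzene; 3 prenyl bromide
Product: 13 1-bromo-2,4-bis(methoxymethoxy)-3-prenylbenzene, via aryllithium 12 (not isolated)
Conditions: LiN(iPr)2, THF, −78 °C; then CuI (10 mol%), 3, −78 °C → 0 °C
Reagents that add atoms: none
Why: Directed ortho-metalation by the non-nucleophilic amide should take the most acidic ring hydrogen, between the two acetal oxygens and meta to bromine, so that neither halogen–metal exchange nor aryne formation intervenes, and copper-catalysed SN2 allylation then installs the prenyl group.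

Step 8
Reactants: 13 1-bromo-2,4-bis(methoxymethoxy)-3-prenylbenzene
Product: 15 2-[2,4-bis(methoxymethoxy)-3-prenylphenyl]ethanol, via aryllithium 14 (not isolated)
Conditions: n-BuLi, THF, −78 °C; then ethylene oxide, BF3·OEt2, −78 °C; then H2O
Reagents that add atoms: ethylene oxide, C1CO1
Why: Bromine–lithium exchange at −78 °C is faster than any deprotonation of the prenyl methylene, and the aryllithium opens BF3-activated ethylene oxide (epoxide ring opening) to the two-carbon alcohol.

Step 9
Reactants: 15 2-[2,4-bis(methoxymethoxy)-3-prenylphenyl]ethanol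
Product: 17 [2,4-bis(methoxymethoxy)-3-prenylphenyl]acetic acid, via arylacetaldehyde 16 (not isolated)
Conditions: TEMPO (20 mol%), PhI(OAc)2, MeCN/H2O, rt
Reagents that add atoms: water, O
Why: Oxoammonium (TEMPO) catalysis with PhI(OAc)2 as terminal oxidant takes the primary alcohol through the aldehyde hydrate to the acid under near-neutral conditions that should spare the acetals, the prenyl group and the electron-rich ring.

Step 10
Reactants: 17 [2,4-bis(methoxymethoxy)-3-prenylphenyl]acetic acid; 9 3,5-dimethoxy-4-prenyl-2-[(4-methylphenyl)sulfonylmethyl]phenol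
Product: 20 (3R)-3-[2,4-bis(methoxymethoxy)-3-prenylphenyl]-5,7-dimethoxy-6-prenylchroman-2-one, via mixed pivalic anhydride 18 (not isolated), via ortho-quinone methide 19 (not isolated)
Conditions: t-BuCOCl (1.05 equiv), iPr2NEt, CH2Cl2, 0 °C; then 9 (1.3 equiv), (2S,3R)-HyperBTM (10 mol%), Cs2CO3, −40 °C → 0 °C; rapid filtration through silica
Reagents that add atoms: none
Why: Cs2CO3 deprotonates the phenol of 9 and sulfinate is expelled (E1cB) to give quinone methide 19, while the isothiourea is N-acylated by mixed anhydride 18 and the acyl ammonium ion is deprotonated to a (Z)-ammonium enolate. The enolate carbon adds to the exocyclic CH2 of 19 (Michael addition, C3–C4) and the phenoxide so formed attacks the acyl ammonium carbonyl (O1–C2), closing the pyranone ring by 6-exo-trig lactonisation and releasing the catalyst. The closest known reaction type is the formal [4+2] of ammonium or azolium enolates with ortho-quinone methides to 3,4-dihydrocoumarins. C3 is the only new stereocentre: the 1,5 O···S contact holds the enolate coplanar with the catalyst and the pseudo-axial phenyl group shields one face, so that the methide is expected to add to the face that gives (3R) with the (2S,3R) catalyst. The step needs C- over O-alkylation and enantiofacial control without later enolisation; the three oxygen donors of ring A moderate the methide enough for the catalysed pathway, its CH2 terminus creates no second stereocentre, and the ortho-acetal substituent twists the C3 aryl group out of conjugation, which together with low temperature and immediate reduction should limit epimerisation.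

Step 11
Reactants: 20 (3R)-3-[2,4-bis(methoxymethoxy)-3-prenylphenyl]-5,7-dimethoxy-6-prenylchroman-2-one
Product: 21 (2R)-2-[2,4-bis(methoxymethoxy)-3-prenylphenyl]-3-(6-hydroxy-2,4-dimethoxy-3-prenylphenyl)propan-1-ol
Conditions: LiAlH4, THF, −40 °C → 0 °C; then H2O
Reagents that add atoms: none
Why: Hydride reduction of the aryl lactone (acyl substitution, then aldehyde reduction) should outpace enolisation at low temperature, so the C3 configuration is carried unchanged into the phenol–alcohol.

Step 12
Reactants: 21 (2R)-2-[2,4-bis(methoxymethoxy)-3-prenylphenyl]-3-(6-hydroxy-2,4-dimethoxy-3-prenylphenyl)propan-1-ol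
Product: 22 (3R)-3-[2,4-bis(methoxymethoxy)-3-prenylphenyl]-5,7-dimethoxy-6-prenylchromane
Conditions: PPh3, DIAD, THF, 0 °C → rt
Reagents that add atoms: none
Why: In this Mitsunobu etherification the primary alcohol is activated as its oxyphosphonium ion and displaced by the only free phenol (ring A) in a 6-exo-tet closure at a non-stereogenic carbon, so C3 is not touched.

Step 13
Reactants: 22 (3R)-3-[2,4-bis(methoxymethoxy)-3-prenylphenyl]-5,7-dimethoxy-6-prenylchromane
Product: 24 4-[(3R)-5,7-dimethoxy-6-prenylchroman-3-yl]-2-prenylbenzene-1,3-diol, via bis(trimethylsilyl) ether 23 (not isolated)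
Conditions: TMSOTf, 2,2'-bipyridyl, CH2Cl2, 0 °C → rt; then H2O
Reagents that add atoms: none
Why: Silyl triflate/2,2'-bipyridyl acetal exchange converts aryl methoxymethyl ethers into aryl silyl ethers without a Brønsted acid, and the labile trimethylsilyl ethers hydrolyse on aqueous work-up, which should avoid acid-catalysed addition of the freed ortho hydroxyls to the 3'-prenyl double bond.

Step 14
Reactants: 24 4-[(3R)-5,7-dimethoxy-6-prenylchroman-3-yl]-2-prenylbenzene-1,3-diol
Product: 25 2-hydroxy-5-[(3R)-5,7-dimethoxy-6-prenylchroman-3-yl]-3-prenylcyclohexa-2,5-diene-1,4-dione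
Conditions: (KSO3)2NO, KH2PO4, acetone/H2O, 0 °C → rt
Reagents that add atoms: potassium nitrosodisulfonate, [K+].[K+].[O-]S(=O)(=O)N([O])S(=O)(=O)[O-]
Why: In the Teuber oxidation the nitroxyl radical abstracts the phenolic hydrogen and a second equivalent delivers oxygen to C5', the only unsubstituted position para to the 2'-hydroxyl and ortho to the 4'-hydroxyl, giving the 2-hydroxy-1,4-benzoquinone tautomer while ring A, which has no free phenol, should stay intact.

**Compound list**
1 | 3,5-dimethoxyphenol | COc1cc(O)cc(OC)c1 | starting material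
2 | (3,5-dimethoxyphenoxy)triisopropylsilane | COc1cc(O[Si](C(C)C)(C(C)C)C(C)C)cc(OC)c1 | intermediate
3 | prenyl bromide (1-bromo-3-methylbut-2-ene) | CC(C)=CCBr | starting material
4 | [2,6-dimethoxy-4-(triisopropylsilyloxy)phenyl]lithium | [Li]c1c(OC)cc(O[Si](C(C)C)(C(C)C)C(C)C)cc1OC | intermediate
5 | (3,5-dimethoxy-4-prenylphenoxy)triisopropylsilane | COc1cc(O[Si](C(C)C)(C(C)C)C(C)C)cc(OC)c1CC=C(C)C | intermediate
6 | 3,5-dimethoxy-4-prenylphenol | COc1cc(O)cc(OC)c1CC=C(C)C | intermediate
7 | 6-hydroxy-2,4-dimethoxy-3-prenylbenzaldehyde | COc1cc(O)c(C=O)c(OC)c1CC=C(C)C | intermediate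
8 | 2-(hydroxymethyl)-3,5-dimethoxy-4-prenylphenol | COc1cc(O)c(CO)c(OC)c1CC=C(C)C | intermediate
9 | 3,5-dimethoxy-4-prenyl-2-[(4-methylphenyl)sulfonylmethyl]phenol | COc1cc(O)c(CS(=O)(=O)c2ccc(C)cc2)c(OC)c1CC=C(C)C | intermediate
10 | 4-bromoresorcinol (4-bromobenzene-1,3-diol) | Oc1ccc(Br)c(O)c1 | starting material
11 | 1-bromo-2,4-bis(methoxymethoxy)benzene | COCOc1ccc(Br)c(OCOC)c1 | intermediate
12 | [3-bromo-2,6-bis(methoxymethoxy)phenyl]lithium | [Li]c1c(OCOC)ccc(Br)c1OCOC | intermediate
13 | 1-bromo-2,4-bis(methoxymethoxy)-3-prenylbenzene | COCOc1ccc(Br)c(OCOC)c1CC=C(C)C | intermediate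
14 | [2,4-bis(methoxymethoxy)-3-prenylphenyl]lithium | [Li]c1ccc(OCOC)c(CC=C(C)C)c1OCOC | intermediate
15 | 2-[2,4-bis(methoxymethoxy)-3-prenylphenyl]ethanol | OCCc1ccc(OCOC)c(CC=C(C)C)c1OCOC | intermediate
16 | [2,4-bis(methoxymethoxy)-3-prenylphenyl]acetaldehyde | O=CCc1ccc(OCOC)c(CC=C(C)C)c1OCOC | intermediate
17 | [2,4-bis(methoxymethoxy)-3-prenylphenyl]acetic acid | OC(=O)Cc1ccc(OCOC)c(CC=C(C)C)c1OCOC | intermediate
18 | [2,4-bis(methoxymethoxy)-3-prenylphenyl]acetic pivalic anhydride | CC(C)(C)C(=O)OC(=O)Cc1ccc(OCOC)c(CC=C(C)C)c1OCOC | intermediate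
19 | 3,5-dimethoxy-6-methylidene-4-prenylcyclohexa-2,4-dien-1-one | C=C1C(=O)C=C(OC)C(CC=C(C)C)=C1OC | intermediate
20 | (3R)-3-[2,4-bis(methoxymethoxy)-3-prenylphenyl]-5,7-dimethoxy-6-prenylchroman-2-one | COc1cc2c(c(OC)c1CC=C(C)C)C[C@H](c1ccc(OCOC)c(CC=C(C)C)c1OCOC)C(=O)O2 | intermediate
21 | (2R)-2-[2,4-bis(methoxymethoxy)-3-prenylphenyl]-3-(6-hydroxy-2,4-dimethoxy-3-prenylphenyl)propan-1-ol | COc1cc(O)c(C[C@H](c2ccc(OCOC)c(CC=C(C)C)c2OCOC)CO)c(OC)c1CC=C(C)C | intermediate
22 | (3R)-3-[2,4-bis(methoxymethoxy)-3-prenylphenyl]-5,7-dimethoxy-6-prenylchromane | COc1cc2c(c(OC)c1CC=C(C)C)C[C@H](c1ccc(OCOC)c(CC=C(C)C)c1OCOC)CO2 | intermediate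
23 | (3R)-3-[2,4-bis(trimethylsilyloxy)-3-prenylphenyl]-5,7-dimethoxy-6-prenylchromane | COc1cc2c(c(OC)c1CC=C(C)C)C[C@H](c1ccc(O[Si](C)(C)C)c(CC=C(C)C)c1O[Si](C)(C)C)CO2 | intermediate
24 | 4-[(3R)-5,7-dimethoxy-6-prenylchroman-3-yl]-2-prenylbenzene-1,3-diol | COc1cc2c(c(OC)c1CC=C(C)C)C[C@H](c1ccc(O)c(CC=C(C)C)c1O)CO2 | intermediate
25 | 2-hydroxy-5-[(3R)-5,7-dimethoxy-6-prenylchroman-3-yl]-3-prenylcyclohexa-2,5-diene-1,4-dione (CNP0241224.1) | COc1cc2c(c(OC)c1CC=C(C)C)C[C@H](C1=CC(=O)C(O)=C(CC=C(C)C)C1=O)CO2 | target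

**Step count**
Total: 14 steps. Longest linear sequence: 10 steps (steps 1–5, then 10–14); the ring B branch (steps 6–9) joins at step 10.

**Steps most likely to fail**

Step 10. The C3 configuration may erode through enolisation of the 3-aryl lactone under carbonate, or the methide may be lost to self-condensation before the catalytic enolate reaches it. The fallback replaces catalysis by stoichiometric auxiliary control and sets out from acid 17. The acid is coupled, through its mixed anhydride 18, with lithiated (R)-4-benzyl-2-oxazolidinone to give (4R)-4-benzyl-3-{[2,4-bis(methoxymethoxy)-3-prenylphenyl]acetyl}oxazolidin-2-one F1. Its sodium (Z)-enolate (NaN(SiMe3)2, THF, −78 °C) is combined with the sodium phenoxide of sulfone 9, which should shed sulfinate on warming to about −40 °C. The enolate then adds to methide 19 on the face away from the benzyl group to give (4R)-4-benzyl-3-[(2R)-2-[2,4-bis(methoxymethoxy)-3-prenylphenyl]-3-(6-hydroxy-2,4-dimethoxy-3-prenylphenyl)propanoyl]oxazolidin-2-one F2. LiBH4 in THF/MeOH at 0 °C cleaves the imide reductively and the route is rejoined at diol 21.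

Step 13. A freed 2'- or 4'-hydroxyl may add to the neighbouring prenyl double bond (dimethylchroman formation) under the Lewis-acidic conditions, or the hindered 2'-acetal may cleave incompletely. The fallback uses fluoride-labile 2-(trimethylsilyl)ethoxymethyl acetals throughout ring B and sets out from 4-bromoresorcinol 10. Alkylation with 2-(trimethylsilyl)ethoxymethyl chloride and iPr2NEt gives 1-bromo-2,4-bis{[2-(trimethylsilyl)ethoxy]methoxy}benzene F3. Lithiation with LiN(iPr)2 and copper-catalysed prenylation with 3 give 1-bromo-3-prenyl-2,4-bis{[2-(trimethylsilyl)ethoxy]methoxy}benzene F4. Br/Li exchange and opening of ethylene oxide give 2-(3-prenyl-2,4-bis{[2-(trimethylsilyl)ethoxy]methoxy}phenyl)ethanol F5, and TEMPO/PhI(OAc)2 oxidation gives (3-prenyl-2,4-bis{[2-(trimethylsilyl)ethoxy]methoxy}phenyl)acetic acid F6. The step 10 conditions with sulfone 9 give (3R)-5,7-dimethoxy-6-prenyl-3-(3-prenyl-2,4-bis{[2-(trimethylsilyl)ethoxy]methoxy}phenyl)chroman-2-one F7. LiAlH4 gives (2R)-3-(6-hydroxy-2,4-dimethoxy-3-prenylphenyl)-2-(3-prenyl-2,4-bis{[2-(trimethylsilyl)ethoxy]methoxy}phenyl)propan-1-ol F8, and Mitsunobu closure gives (3R)-5,7-dimethoxy-6-prenyl-3-(3-prenyl-2,4-bis{[2-(trimethylsilyl)ethoxy]methoxy}phenyl)chromane F9. Bu4NF in DMPU at 60 °C then removes both acetals by fluoride-triggered fragmentation, with no acid present, and the route is rejoined at diol 24.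

Step 14. Over-oxidation, attack on the prenyl groups or ring A, or oxidative coupling of the resorcinol ring may take the place of clean oxygenation at C5'. The fallback installs the C5' oxygen by formylation and Dakin oxidation and sets out from 24. Magnesium-mediated ortho-formylation (MgCl2, Et3N, (CH2O)n) can only reach C5', the sole free position ortho to a hydroxyl, and gives 5-[(3R)-5,7-dimethoxy-6-prenylchroman-3-yl]-2,4-dihydroxy-3-prenylbenzaldehyde F10. Dakin oxidation (H2O2, NaOH, degassed, 0 °C) gives 5-[(3R)-5,7-dimethoxy-6-prenylchroman-3-yl]-3-prenylbenzene-1,2,4-triol F11. Mild oxidation of this hydroxyquinol with Ag2O in ether (or air) returns the route at target 25.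

**Further compounds**
F1 | step 10 | (4R)-4-benzyl-3-{[2,4-bis(methoxymethoxy)-3-prenylphenyl]acetyl}oxazolidin-2-one | O=C1OC[C@@H](Cc2ccccc2)N1C(=O)Cc1ccc(OCOC)c(CC=C(C)C)c1OCOC
F2 | step 10 | (4R)-4-benzyl-3-[(2R)-2-[2,4-bis(methoxymethoxy)-3-prenylphenyl]-3-(6-hydroxy-2,4-dimethoxy-3-prenylphenyl)propanoyl]oxazolidin-2-one | COc1cc(O)c(C[C@H](c2ccc(OCOC)c(CC=C(C)C)c2OCOC)C(=O)N2[C@H](Cc3ccccc3)COC2=O)c(OC)c1CC=C(C)C
F3 | step 13 | 1-bromo-2,4-bis{[2-(trimethylsilyl)ethoxy]methoxy}benzene | C[Si](C)(C)CCOCOc1ccc(Br)c(OCOCC[Si](C)(C)C)c1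
F4 | step 13 | 1-bromo-3-prenyl-2,4-bis{[2-(trimethylsilyl)ethoxy]methoxy}benzene | C[Si](C)(C)CCOCOc1ccc(Br)c(OCOCC[Si](C)(C)C)c1CC=C(C)C
F5 | step 13 | 2-(3-prenyl-2,4-bis{[2-(trimethylsilyl)ethoxy]methoxy}phenyl)ethanol | OCCc1ccc(OCOCC[Si](C)(C)C)c(CC=C(C)C)c1OCOCC[Si](C)(C)C
F6 | step 13 | (3-prenyl-2,4-bis{[2-(trimethylsilyl)ethoxy]methoxy}phenyl)acetic acid | OC(=O)Cc1ccc(OCOCC[Si](C)(C)C)c(CC=C(C)C)c1OCOCC[Si](C)(C)C
F7 | step 13 | (3R)-5,7-dimethoxy-6-prenyl-3-(3-prenyl-2,4-bis{[2-(trimethylsilyl)ethoxy]methoxy}phenyl)chroman-2-one | COc1cc2c(c(OC)c1CC=C(C)C)C[C@H](c1ccc(OCOCC[Si](C)(C)C)c(CC=C(C)C)c1OCOCC[Si](C)(C)C)C(=O)O2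
F8 | step 13 | (2R)-3-(6-hydroxy-2,4-dimethoxy-3-prenylphenyl)-2-(3-prenyl-2,4-bis{[2-(trimethylsilyl)ethoxy]methoxy}phenyl)propan-1-ol | COc1cc(O)c(C[C@H](c2ccc(OCOCC[Si](C)(C)C)c(CC=C(C)C)c2OCOCC[Si](C)(C)C)CO)c(OC)c1CC=C(C)C
F9 | step 13 | (3R)-5,7-dimethoxy-6-prenyl-3-(3-prenyl-2,4-bis{[2-(trimethylsilyl)ethoxy]methoxy}phenyl)chromane | COc1cc2c(c(OC)c1CC=C(C)C)C[C@H](c1ccc(OCOCC[Si](C)(C)C)c(CC=C(C)C)c1OCOCC[Si](C)(C)C)CO2
F10 | step 14 | 5-[(3R)-5,7-dimethoxy-6-prenylchroman-3-yl]-2,4-dihydroxy-3-prenylbenzaldehyde | COc1cc2c(c(OC)c1CC=C(C)C)C[C@H](c1cc(C=O)c(O)c(CC=C(C)C)c1O)CO2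
F11 | step 14 | 5-[(3R)-5,7-dimethoxy-6-prenylchroman-3-yl]-3-prenylbenzene-1,2,4-triol | COc1cc2c(c(OC)c1CC=C(C)C)C[C@H](c1cc(O)c(O)c(CC=C(C)C)c1O)CO2
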